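**Retrosynthetic overview**
1. Target 14 ⇒ (Z)-bromodienyne 13. Ring B, the spiro carbon C6 and the C7 carbinol come from one cation–olefin closure of the C1–C6 bond: the ring-A alkene C6=C7 attacks an activated alkyne terminus and water quenches the C7 cation. This is the bond and the cation of the farnesyl → bisabolyl step.
2. The (Z)-BrCH= geometry is fixed before ring closure: anti-hydroiodination of a 1-bromoalkyne, then iodide-selective Sonogashira coupling.
3. Side chain ⇒ Negishi coupling of vinyl triflate 5. The C9 bromide cannot come from a bromonium closure (that would put Br on C10), so it is installed on ring A by SN2 inversion and then used to steer the closure.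
4. Ring A and the only catalyst-controlled stereocentre ⇒ ketoisophorone by asymmetric transfer hydrogenation.
5. Ring order: ring A is carried from the starting material; ring B is closed in the last step.

Assumption: positions are named with chamigrane numbering (ring B = C1–C5 with C15 on C3, C6 = spiro carbon, ring A = C7–C11); the target is 6S,7S,9R,3(15)Z, and the same C–Br arrangement is "4S" in the monocyclic intermediates only because CIP priorities change.

**Route**

Step 1
Reactants: 1 2,6,6-trimethylcyclohex-2-ene-1,4-dione (ketoisophorone)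
Product: 2 (4S)-4-hydroxy-2,6,6-trimethylcyclohex-2-en-1-one
Conditions: RuCl(p-cymene)[(S,S)-TsDPEN] (0.5 mol %), HCO2H/Et3N (5:2), CH2Cl2, 25 °C
Reagents that add atoms: none
Why: Noyori asymmetric transfer hydrogenation reduces only the unhindered C4 carbonyl (C1 is flanked by CMe2 and C(Me)=), and the (S,S)-catalyst should give the 4S alcohol by the aryl-ketone model with the C=C in the aryl role (the antipodal catalyst is used if the rotation shows the opposite sense).

Step 2
Reactants: 2 (4S)-4-hydroxy-2,6,6-trimethylcyclohex-2-en-1-one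
Product: 3 (4R,6R)-4-hydroxy-2,2,6-trimethylcyclohexan-1-one
Conditions: H2 (1 atm), [Ir(cod)(PCy3)(py)]PF6 (2 mol %), CH2Cl2, 0 → 25 °C
Reagents that add atoms: none
Why: Hydroxyl-directed (Crabtree) hydrogenation adds H2 syn to OH and gives the trans isomer, whose OH can sit axial for the next substitution; the carbinol centre is untouched and the new C6 centre is erased in step 4.

Step 3
Reactants: 3 (4R,6R)-4-hydroxy-2,2,6-trimethylcyclohexan-1-one
Product: 4 (4S,6R)-4-bromo-2,2,6-trimethylcyclohexan-1-one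
Conditions: CBr4, PPh3, CH2Cl2, 0 °C
Reagents that add atoms: carbon tetrabromide, BrC(Br)(Br)Br
Why: Appel bromination displaces the axial alkoxyphosphonium by bromide along the open equatorial trajectory (SN2, inversion), which sets the C–Br configuration of the target (equatorial Br, cis to the 6-methyl).

Step 4
Reactants: 4 (4S,6R)-4-bromo-2,2,6-trimethylcyclohexan-1-one
Product: 5 (4S)-4-bromo-2,6,6-trimethylcyclohex-1-en-1-yl trifluoromethanesulfonate
Conditions: Tf2O, 2,6-di-tert-butyl-4-methylpyridine, CH2Cl2, 0 → 25 °C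
Reagents that add atoms: trifluoromethanesulfonic anhydride, O=S(=O)(OS(=O)(=O)C(F)(F)F)C(F)(F)F
Why: Stang enol triflation without a free enolate (an enolate would displace the γ-bromide by 1,3-elimination); only C6 carries an α-hydrogen, so the tetrasubstituted triflate forms regiospecifically.

Step 5
Reactants: 5 (4S)-4-bromo-2,6,6-trimethylcyclohex-1-en-1-yl trifluoromethanesulfonate; 6 (4-bromobut-1-yn-1-yl)trimethylsilane
Product: 8 {4-[(4S)-4-bromo-2,6,6-trimethylcyclohex-1-en-1-yl]but-1-yn-1-yl}trimethylsilane, via organozinc bromide 7 (not isolated)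
Conditions: 6, Zn dust, LiCl, THF, 50 °C; then 5, PdCl2(dppf) (5 mol %), THF/NMP, 60 °C
Reagents that add atoms: (4-bromobut-1-yn-1-yl)trimethylsilane (6), C[Si](C)(C)C#CCCBr
Why: Negishi sp3–sp2 coupling; zerovalent palladium inserts into the vinyl triflate far faster than into the unactivated secondary C–Br, and the alkylzinc tolerates both the bromide and the silylalkyne.

Step 6
Reactants: 8 {4-[(4S)-4-bromo-2,6,6-trimethylcyclohex-1-en-1-yl]but-1-yn-1-yl}trimethylsilane
Product: 9 (4S)-4-bromo-1-(4-bromobut-3-yn-1-yl)-2,6,6-trimethylcyclohex-1-ene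
Conditions: NBS, AgNO3 (10 mol %), acetone, 25 °C, dark
Reagents that add atoms: N-bromosuccinimide, O=C1CCC(=O)N1Br
Why: Silver-catalysed bromodesilylation (ipso substitution through the silver acetylide) gives the 1-bromoalkyne; in dry acetone in the dark NBS should leave the tetrasubstituted alkene alone.

Step 7
Reactants: 9 (4S)-4-bromo-1-(4-bromobut-3-yn-1-yl)-2,6,6-trimethylcyclohex-1-ene
Product: 10 (4S)-4-bromo-1-[(3Z)-4-bromo-3-iodobut-3-en-1-yl]-2,6,6-trimethylcyclohex-1-ene
Conditions: LiI, Pd(OAc)2 (5 mol %), AcOH, 25 °C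
Reagents that add atoms: lithium iodide, [Li+].[I-]
Why: Anti-hydroiodination of a 1-haloalkyne: iodide adds to the alkyne carbon remote from Br, trans to divalent palladium, and protonolysis with retention gives net anti H–I addition, so I and Br end up cis (Z).

Step 8
Reactants: 10 (4S)-4-bromo-1-[(3Z)-4-bromo-3-iodobut-3-en-1-yl]-2,6,6-trimethylcyclohex-1-ene; 11 ethynyltrimethylsilane
Product: 13 (4S)-4-bromo-1-[(3Z)-3-(bromomethylidene)pent-4-yn-1-yl]-2,6,6-trimethylcyclohex-1-ene, via silylated enyne 12 (not isolated)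
Conditions: 11, PdCl2(PPh3)2 (3 mol %), CuI (5 mol %), i-Pr2NH, THF, 25 °C; then K2CO3 (0.2 equiv), MeOH, 25 °C
Reagents that add atoms: ethynyltrimethylsilane (11), C#C[Si](C)(C)C
Why: Sonogashira coupling occurs only at C–I (much faster oxidative addition than at vinyl or alkyl C–Br) with retention, so the ethynyl group ends up cis to Br and the (Z)-bromomethylidene geometry is fixed; methanolysis then removes the silyl group.

Step 9
Reactants: 13 (4S)-4-bromo-1-[(3Z)-3-(bromomethylidene)pent-4-yn-1-yl]-2,6,6-trimethylcyclohex-1-ene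
Product: 14 (1S,3R,6S,9Z)-3-bromo-9-(bromomethylidene)-1,5,5-trimethylspiro[5.5]undec-7-en-1-ol
Conditions: [Au(NCMe){P(t-Bu)2(2-biphenylyl)}]SbF6 (5 mol %), H2O (5 equiv), 1,4-dioxane, 25 °C
Reagents that add atoms: water, O
Why: Proposed new method: a gold-initiated cation–olefin spirocyclisation (closest known type: monovalent-gold-catalysed 6-endo-dig hydroxycyclisation of 1,6-enynes and gold-initiated polyene cyclisations) in which C6 of the tetrasubstituted alkene attacks the unsubstituted alkyne terminus C1 (attack at C2 would join two fully substituted carbons next to CMe2, and charge building at C2 in the endo mode is allylically stabilised by the bromovinyl group), water adds to the tertiary C7 cation anti to the new C1–C6 bond and protodeauration leaves C1=C2; the alkene reacts through the half-chair with equatorial Br, so C1 enters axially at C6 anti to the pseudoaxial C11 methyl (cis to Br) and OH enters axially at C7 on the other face, giving 6S,7S.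

**Compound list**
1 | 2,6,6-trimethylcyclohex-2-ene-1,4-dione (ketoisophorone) | CC1=CC(=O)CC(C)(C)C1=O | starting material
2 | (4S)-4-hydroxy-2,6,6-trimethylcyclohex-2-en-1-one | CC1(C)C[C@H](O)C=C(C)C1=O | intermediate
3 | (4R,6R)-4-hydroxy-2,2,6-trimethylcyclohexan-1-one | CC1(C)C[C@H](O)C[C@@H](C)C1=O | intermediate
4 | (4S,6R)-4-bromo-2,2,6-trimethylcyclohexan-1-one | CC1(C)C[C@@H](Br)C[C@@H](C)C1=O | intermediate
5 | (4S)-4-bromo-2,6,6-trimethylcyclohex-1-en-1-yl trifluoromethanesulfonate | CC1(C)C[C@@H](Br)CC(C)=C1OS(=O)(=O)C(F)(F)F | intermediate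
6 | (4-bromobut-1-yn-1-yl)trimethylsilane | C[Si](C)(C)C#CCCBr | starting material
7 | [4-(trimethylsilyl)but-3-yn-1-yl]zinc bromide | C[Si](C)(C)C#CCC[Zn]Br | intermediate
8 | {4-[(4S)-4-bromo-2,6,6-trimethylcyclohex-1-en-1-yl]but-1-yn-1-yl}trimethylsilane | CC1(C)C[C@@H](Br)CC(C)=C1CCC#C[Si](C)(C)C | intermediate
9 | (4S)-4-bromo-1-(4-bromobut-3-yn-1-yl)-2,6,6-trimethylcyclohex-1-ene | CC1(C)C[C@@H](Br)CC(C)=C1CCC#CBr | intermediate
10 | (4S)-4-bromo-1-[(3Z)-4-bromo-3-iodobut-3-en-1-yl]-2,6,6-trimethylcyclohex-1-ene | CC1(C)C[C@@H](Br)CC(C)=C1CC/C(I)=C/Br | intermediate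
11 | ethynyltrimethylsilane | C#C[Si](C)(C)C | starting material
12 | {(3Z)-3-(bromomethylidene)-5-[(4S)-4-bromo-2,6,6-trimethylcyclohex-1-en-1-yl]pent-1-yn-1-yl}trimethylsilane | CC1(C)C[C@@H](Br)CC(C)=C1CC/C(=C/Br)C#C[Si](C)(C)C | intermediate
13 | (4S)-4-bromo-1-[(3Z)-3-(bromomethylidene)pent-4-yn-1-yl]-2,6,6-trimethylcyclohex-1-ene | CC1(C)C[C@@H](Br)CC(C)=C1CC/C(=C/Br)C#C | intermediate
14 | (1S,3R,6S,9Z)-3-bromo-9-(bromomethylidene)-1,5,5-trimethylspiro[5.5]undec-7-en-1-ol | CC1(C)C[C@@H](Br)C[C@](C)(O)[C@@]12C=C/C(=C\Br)CC2 | target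

**Count and risks**
Total steps: 9. Longest linear sequence: 9 (from 1).

Most likely to fail:

Step 9. The closure may go 5-exo-dig or through C7 to fused rings, the alkyne may simply be hydrated, or the C7 cation may eliminate. The fallback sets out from 5 and comes back at 14, using an ynone whose conjugation forces attack at the alkyne terminus. Negishi coupling of 5 with (3-ethoxy-3-oxopropyl)zinc bromide gives ethyl 3-[(4S)-4-bromo-2,6,6-trimethylcyclohex-1-en-1-yl]propanoate F1. MeNH(OMe)·HCl/i-PrMgCl converts it into 3-[(4S)-4-bromo-2,6,6-trimethylcyclohex-1-en-1-yl]-N-methoxy-N-methylpropanamide F2, and ethynylmagnesium bromide then gives 5-[(4S)-4-bromo-2,6,6-trimethylcyclohex-1-en-1-yl]pent-1-yn-3-one F3. The same gold/water conditions close ring B to (6S,7S,9R)-9-bromo-7-hydroxy-7,11,11-trimethylspiro[5.5]undec-1-en-3-one F4. Wittig bromomethylenation with Ph3P=CHBr then gives 14, but as a mixture with its E isomer that has to be separated on AgNO3-impregnated silica; the alkene geometry is no longer controlled in this fallback.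

Step 7. Iodide may attack bromine instead of carbon (halogen scrambling), or the anti selectivity may be incomplete. The fallback sets out from 8 and comes back at 12, using haloboration in place of hydrohalogenation. K2CO3/MeOH gives (4S)-4-bromo-1-(but-3-yn-1-yl)-2,6,6-trimethylcyclohex-1-ene F5. Syn-bromoboration with BBr3 at −78 °C and pinacol quench gives 2-[(1Z)-2-bromo-4-[(4S)-4-bromo-2,6,6-trimethylcyclohex-1-en-1-yl]but-1-en-1-yl]-4,4,5,5-tetramethyl-1,3,2-dioxaborolane F6. Negishi coupling of the C–Br bond with [(trimethylsilyl)ethynyl]zinc bromide (Pd[P(t-Bu)3]2, retention) gives 2-[(1Z)-4-[(4S)-4-bromo-2,6,6-trimethylcyclohex-1-en-1-yl]-2-[(trimethylsilyl)ethynyl]but-1-en-1-yl]-4,4,5,5-tetramethyl-1,3,2-dioxaborolane F7. Bromodeboronation with CuBr2 (retention) then gives 12. BBr3 may not spare the ring-A alkene.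

Step 5. The tetrasubstituted triflate is hindered and β-hydride elimination can compete. The fallback sets out from 4 and comes back at 8, replacing cross-coupling by carbonyl addition and dehydration. The organocerium reagent made from 6 (Mg, then CeCl3) adds to ketone 4 to give (4S,6R)-4-bromo-2,2,6-trimethyl-1-[4-(trimethylsilyl)but-3-yn-1-yl]cyclohexan-1-ol F8. Dehydration (SOCl2, pyridine) towards the only ring α-hydrogen gives 8; the exocyclic alkene isomer is the expected by-product.

Further compounds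
F1 | step 9 | ethyl 3-[(4S)-4-bromo-2,6,6-trimethylcyclohex-1-en-1-yl]propanoate | CC1(C)C[C@@H](Br)CC(C)=C1CCC(=O)OCC
F2 | step 9 | 3-[(4S)-4-bromo-2,6,6-trimethylcyclohex-1-en-1-yl]-N-methoxy-N-methylpropanamide | CC1(C)C[C@@H](Br)CC(C)=C1CCC(=O)N(C)OC
F3 | step 9 | 5-[(4S)-4-bromo-2,6,6-trimethylcyclohex-1-en-1-yl]pent-1-yn-3-one | CC1(C)C[C@@H](Br)CC(C)=C1CCC(=O)C#C
F4 | step 9 | (6S,7S,9R)-9-bromo-7-hydroxy-7,11,11-trimethylspiro[5.5]undec-1-en-3-one | CC1(C)C[C@@H](Br)C[C@](C)(O)[C@@]12C=CC(=O)CC2
F5 | step 7 | (4S)-4-bromo-1-(but-3-yn-1-yl)-2,6,6-trimethylcyclohex-1-ene | CC1(C)C[C@@H](Br)CC(C)=C1CCC#C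
F6 | step 7 | 2-[(1Z)-2-bromo-4-[(4S)-4-bromo-2,6,6-trimethylcyclohex-1-en-1-yl]but-1-en-1-yl]-4,4,5,5-tetramethyl-1,3,2-dioxaborolane | CC1(C)C[C@@H](Br)CC(C)=C1CC/C(Br)=C/B1OC(C)(C)C(C)(C)O1
F7 | step 7 | 2-[(1Z)-4-[(4S)-4-bromo-2,6,6-trimethylcyclohex-1-en-1-yl]-2-[(trimethylsilyl)ethynyl]but-1-en-1-yl]-4,4,5,5-tetramethyl-1,3,2-dioxaborolane | CC1(C)C[C@@H](Br)CC(C)=C1CC/C(C#C[Si](C)(C)C)=C/B1OC(C)(C)C(C)(C)O1
F8 | step 5 | (4S,6R)-4-bromo-2,2,6-trimethyl-1-[4-(trimethylsilyl)but-3-yn-1-yl]cyclohexan-1-ol | CC1(C)C[C@@H](Br)C[C@@H](C)C1(O)CCC#C[Si](C)(C)C
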